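**Plan**

1. The target is an achiral biflavone ether. Unit 1 is a 5,7-dihydroxy-4'-methoxyflavone that carries the ether oxygen on C8. Unit 2 is a 5-hydroxy-7-methoxyflavone whose ring B carries the same oxygen on its para carbon.
2. Retrosynthesis: after removal of a C7 acetate, both C5–O bonds are cut. Each C5 hydroxyl lies peri to the C4 carbonyl of ring C, so in the dideoxy precursor the two C5–H bonds are the only ones a carbonyl-bound metal can reach. Without these oxygens, ring A of unit 1 is a pyrogallol ring (O7, O8, O1) and ring A of unit 2 a resorcinol ring, so the aryloxy group can only sit on C8, never on C6.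
3. Further cuts: ring C of unit 2 (O1–C2 and C2–C3, through a chalcone from paeonol), the diaryl ether C–O bond (SNAr on 4-fluorobenzaldehyde), and ring C of unit 1 (C-aroylation of gallacetophenone with 4-methoxybenzoyl chloride, then cyclodehydration).
4. Forward order: ring C of unit 1, O7 benzylation, ether bond, chalcone, ring C of unit 2, benzyl-to-acetate exchange, twofold C5–H hydroxylation, deacetylation.
5. Stereochemistry: the target has none; the only stereo element on the way, the E alkene of the chalcone, is set thermodynamically and is consumed on cyclisation.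

Key step: step 9

Remark: should the C7 acetate partly exchange to the trifluoroacetate in the acidic medium of step 9, the material still converges on the target in step 10, because both esters are cleaved there.

**Route**

Step 1
Reactants: 1 gallacetophenone (1-(2,3,4-trihydroxyphenyl)ethanone); 2 4-methoxybenzoyl chloride
Product: 3 1-(4-methoxyphenyl)-3-(2,3,4-trihydroxyphenyl)propane-1,3-dione
Conditions: LiN(SiMe3)2 (5.2 equiv), THF, −78 °C, then 2, −78 °C to rt; aq. HCl
Reagents that add atoms: none
Why: Excess LiN(SiMe3)2 turns the three phenols into lithium phenoxides and the methyl ketone into its enolate, which is C-aroylated by the acid chloride in a Claisen-type condensation (the polyanion variant of the Baker–Venkataraman flavone route), so the 1,3-diketone should form without protecting groups.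

Step 2
Reactants: 3 1-(4-methoxyphenyl)-3-(2,3,4-trihydroxyphenyl)propane-1,3-dione
Product: 4 7,8-dihydroxy-4'-methoxyflavone
Conditions: H2SO4 (cat.), AcOH, 95 °C
Reagents that add atoms: none
Why: Acid-catalysed cyclodehydration of the 2-hydroxyaryl 1,3-diketone closes ring C of unit 1, and only the phenol ortho to the keto group can reach the aroyl carbonyl in a six-membered closure.

Step 3
Reactants: 4 7,8-dihydroxy-4'-methoxyflavone
Product: 5 7-benzyloxy-8-hydroxy-4'-methoxyflavone
Conditions: BnBr (1.05 equiv), KHCO3, DMF, 40 °C, N2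
Reagents that add atoms: benzyl bromide, BrCc1ccccc1
Why: The C7 hydroxyl is conjugated through C4a with the ring C carbonyl and is therefore much more acidic than the C8 hydroxyl, so a hydrogen carbonate base should form only the C7 phenoxide and a Williamson etherification with one equivalent of benzyl bromide should benzylate O7 alone.

Step 4
Reactants: 5 7-benzyloxy-8-hydroxy-4'-methoxyflavone; 6 4-fluorobenzaldehyde
Product: 7 4-{[7-benzyloxy-2-(4-methoxyphenyl)-4-oxo-4H-chromen-8-yl]oxy}benzaldehyde
Conditions: K2CO3 (2 equiv), DMSO, 100 °C, N2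
Reagents that add atoms: none
Why: Nucleophilic aromatic substitution (addition–elimination) of the C8 phenoxide on the para-formyl-activated aryl fluoride is a standard diaryl ether synthesis that tolerates phenoxides with two ortho substituents, and the benzyl ether and chromone are inert to carbonate in a dry dipolar solvent.

Step 5
Reactants: 7 4-{[7-benzyloxy-2-(4-methoxyphenyl)-4-oxo-4H-chromen-8-yl]oxy}benzaldehyde; 8 paeonol (1-(2-hydroxy-4-methoxyphenyl)ethanone)
Product: 9 (E)-3-(4-{[7-benzyloxy-2-(4-methoxyphenyl)-4-oxo-4H-chromen-8-yl]oxy}phenyl)-1-(2-hydroxy-4-methoxyphenyl)prop-2-en-1-one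
Conditions: KOH (50% aq.), EtOH–THF, 0 °C to rt; then cold dilute HCl
Reagents that add atoms: none
Why: Claisen–Schmidt condensation of the paeonol enolate with the non-enolisable aryl aldehyde, followed by E1cB loss of water, should give the thermodynamically preferred E 2'-hydroxychalcone, and the fully O-substituted chromone of unit 1 is expected to tolerate ethanolic KOH at room temperature.

Step 6
Reactants: 9 the E chalcone from step 5
Product: 10 7-benzyloxy-2-(4-methoxyphenyl)-8-[4-(7-methoxy-4-oxo-4H-chromen-2-yl)phenoxy]-4H-chromen-4-one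
Conditions: I2 (10 mol %), DMSO, 130 °C; aq. Na2S2O3
Reagents that add atoms: none
Why: Iodine-catalysed oxidative cyclisation of a 2'-hydroxychalcone in DMSO (oxa-Michael closure, α-iodination and loss of HI, with DMSO reoxidising iodide) is the standard chalcone-to-flavone conversion, and it closes ring C of unit 2 through the only phenol ortho to the enone.

Step 7
Reactants: 10 the benzyl-protected biflavone ether
Product: 11 7-hydroxy-2-(4-methoxyphenyl)-8-[4-(7-methoxy-4-oxo-4H-chromen-2-yl)phenoxy]-4H-chromen-4-one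
Conditions: H2 (1 atm), 10% Pd/C, THF–MeOH, rt
Reagents that add atoms: none
Why: Hydrogenolysis of a benzyl aryl ether over Pd/C is much faster than reduction of the conjugated C2=C3 bonds of the chromones, and the diaryl ether and methyl ethers are untouched if the reaction is stopped at full conversion.

Step 8
Reactants: 11 the C7 phenol
Product: 12 7-acetoxy-2-(4-methoxyphenyl)-8-[4-(7-methoxy-4-oxo-4H-chromen-2-yl)phenoxy]-4H-chromen-4-one (5,5''-dideoxy biflavone acetate)
Conditions: Ac2O, pyridine, DMAP (cat.), CH2Cl2, rt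
Reagents that add atoms: acetic anhydride, CC(=O)OC(C)=O
Why: DMAP-catalysed O-acylation of the acidic C7 phenol gives the electron-poor aryl acetate that shields ring A of unit 1 from the oxidant of the next step.

Step 9
Reactants: 12 the 5,5''-dideoxy biflavone acetate
Product: 14 7-acetoxy-5-hydroxy-8-[4-(5-hydroxy-7-methoxy-4-oxo-4H-chromen-2-yl)phenoxy]-2-(4-methoxyphenyl)-4H-chromen-4-one (7-O-acetyl target), via bis-trifluoroacetate 13 (not isolated)
Conditions: [RuCl2(p-cymene)]2 (10 mol %), PhI(OCOCF3)2 (4.4 equiv), CF3CO2H/(CF3CO)2O (3:1), 80 °C; then aq. NaHCO3, EtOAc, rt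
Reagents that add atoms: [bis(trifluoroacetoxy)iodo]benzene, O=C(O[I](OC(=O)C(F)(F)F)c1ccccc1)C(F)(F)F; trifluoroacetic acid, OC(=O)C(F)(F)F (same trifluoroacetate pool, source of the two C5 oxygens)
Why: Each C4 carbonyl oxygen binds divalent ruthenium and delivers it to its peri C5–H by carboxylate-assisted metalation, giving a five-membered ruthenacycle (Ru, O, C4, C4a, C5) that PhI(OCOCF3)2 oxidises to a tetravalent ruthenium aryl trifluoroacetate, from which C–O reductive elimination releases the C5 trifluoroacetate and divalent ruthenium. The closest known reaction is the ketone-directed ruthenium-catalysed ortho C–H hydroxylation established at C5 of single flavones and chromones, run here at both chromone carbonyls of one molecule with doubled catalyst and oxidant; the two sites are electronically insulated by the ether bridge and should react independently. No ring is closed and no stereocentre is formed, and the two new bonds are the C5–O bonds of unit 1 and unit 2. The step must avoid C3–H, C6–H, the anisyl ring and the central aryloxy ring; only C5–H can form a five-membered chelate with the carbonyl, and the C7 acetate and the protonated chromones keep all rings too electron-poor for direct attack by the trivalent iodine reagent. Each new oxygen stays masked as its trifluoroacetate in the anhydride medium, which prevents over-oxidation, and hydrogen carbonate at work-up cleaves only these activated esters and leaves the C7 acetate.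

Step 10
Reactants: 14 the 7-O-acetyl target
Product: 15 5,7-dihydroxy-8-[4-(5-hydroxy-7-methoxy-4-oxo-4H-chromen-2-yl)phenoxy]-2-(4-methoxyphenyl)-4H-chromen-4-one (target, CNP0124888.0)
Conditions: K2CO3 (0.3 equiv), MeOH–THF, 0 °C; then AcOH
Reagents that add atoms: none
Why: Base-catalysed methanolysis (transesterification) of the activated aryl acetate should proceed at 0 °C, where the two hydrogen-bonded C5 hydroxyls, the methyl ethers, the diaryl ether and the chromone rings are unaffected.

**Compound list**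

1 | gallacetophenone (1-(2,3,4-trihydroxyphenyl)ethanone) | CC(=O)c1ccc(O)c(O)c1O | starting material
2 | 4-methoxybenzoyl chloride | COc1ccc(C(Cl)=O)cc1 | starting material
3 | 1-(4-methoxyphenyl)-3-(2,3,4-trihydroxyphenyl)propane-1,3-dione | COc1ccc(C(=O)CC(=O)c2ccc(O)c(O)c2O)cc1 | intermediate
4 | 7,8-dihydroxy-4'-methoxyflavone | COc1ccc(-c2cc(=O)c3ccc(O)c(O)c3o2)cc1 | intermediate
5 | 7-benzyloxy-8-hydroxy-4'-methoxyflavone | COc1ccc(-c2cc(=O)c3ccc(OCc4ccccc4)c(O)c3o2)cc1 | intermediate
6 | 4-fluorobenzaldehyde | O=Cc1ccc(F)cc1 | starting material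
7 | 4-{[7-benzyloxy-2-(4-methoxyphenyl)-4-oxo-4H-chromen-8-yl]oxy}benzaldehyde | COc1ccc(-c2cc(=O)c3ccc(OCc4ccccc4)c(Oc4ccc(C=O)cc4)c3o2)cc1 | intermediate
8 | paeonol (1-(2-hydroxy-4-methoxyphenyl)ethanone) | COc1ccc(C(C)=O)c(O)c1 | starting material
9 | (E)-3-(4-{[7-benzyloxy-2-(4-methoxyphenyl)-4-oxo-4H-chromen-8-yl]oxy}phenyl)-1-(2-hydroxy-4-methoxyphenyl)prop-2-en-1-one | COc1ccc(-c2cc(=O)c3ccc(OCc4ccccc4)c(Oc4ccc(/C=C/C(=O)c5ccc(OC)cc5O)cc4)c3o2)cc1 | intermediate
10 | 7-benzyloxy-2-(4-methoxyphenyl)-8-[4-(7-methoxy-4-oxo-4H-chromen-2-yl)phenoxy]-4H-chromen-4-one | COc1ccc(-c2cc(=O)c3ccc(OCc4ccccc4)c(Oc4ccc(-c5cc(=O)c6ccc(OC)cc6o5)cc4)c3o2)cc1 | intermediate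
11 | 7-hydroxy-2-(4-methoxyphenyl)-8-[4-(7-methoxy-4-oxo-4H-chromen-2-yl)phenoxy]-4H-chromen-4-one | COc1ccc(-c2cc(=O)c3ccc(O)c(Oc4ccc(-c5cc(=O)c6ccc(OC)cc6o5)cc4)c3o2)cc1 | intermediate
12 | 7-acetoxy-2-(4-methoxyphenyl)-8-[4-(7-methoxy-4-oxo-4H-chromen-2-yl)phenoxy]-4H-chromen-4-one (key-step precursor) | COc1ccc(-c2cc(=O)c3ccc(OC(C)=O)c(Oc4ccc(-c5cc(=O)c6ccc(OC)cc6o5)cc4)c3o2)cc1 | intermediate
13 | 7-acetoxy-2-(4-methoxyphenyl)-8-{4-[7-methoxy-4-oxo-5-(trifluoroacetoxy)-4H-chromen-2-yl]phenoxy}-5-(trifluoroacetoxy)-4H-chromen-4-one (bis-trifluoroacetate, not isolated) | COc1ccc(-c2cc(=O)c3c(OC(=O)C(F)(F)F)cc(OC(C)=O)c(Oc4ccc(-c5cc(=O)c6c(OC(=O)C(F)(F)F)cc(OC)cc6o5)cc4)c3o2)cc1 | intermediate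
14 | 7-acetoxy-5-hydroxy-8-[4-(5-hydroxy-7-methoxy-4-oxo-4H-chromen-2-yl)phenoxy]-2-(4-methoxyphenyl)-4H-chromen-4-one (key-step product) | COc1ccc(-c2cc(=O)c3c(O)cc(OC(C)=O)c(Oc4ccc(-c5cc(=O)c6c(O)cc(OC)cc6o5)cc4)c3o2)cc1 | intermediate
15 | 5,7-dihydroxy-8-[4-(5-hydroxy-7-methoxy-4-oxo-4H-chromen-2-yl)phenoxy]-2-(4-methoxyphenyl)-4H-chromen-4-one | COc1ccc(-c2cc(=O)c3c(O)cc(O)c(Oc4ccc(-c5cc(=O)c6c(O)cc(OC)cc6o5)cc4)c3o2)cc1 | target

**Step count and risks**

Total steps: 10. Longest linear sequence: 10 steps (from gallacetophenone 1; the route is fully linear).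

Steps most likely to fail:

Step 9. The second C–H oxygenation may stall as the catalyst decays, and long exposure to the trivalent iodine oxidant at 80 °C may start to oxidise the anisyl and aryloxy rings. The fallback sets out from aldehyde 7 and returns at target 15. It brings the C5 oxygen of unit 2 in with a symmetric building block, so that only one single-site hydroxylation of the precedented kind remains. Aldehyde 7 would be condensed (KOH, EtOH–THF) with 2,6-dihydroxy-4-methoxyacetophenone F1 to the E chalcone F2. I2 in DMSO would close either of its two equivalent phenols onto the enone and give the 5''-hydroxy benzyl ether F3. Hydrogenolysis (H2, Pd/C) would give the diol F4, and Ac2O/pyridine/DMAP at 50 °C the diacetate F5. One carbonyl-directed hydroxylation under the step 9 conditions with half the catalyst and oxidant should then pass through the C5 trifluoroacetate F6 (not isolated) to the monophenol diacetate F7. K2CO3 in MeOH would remove both acetates and deliver 15.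

Step 5. During the slow condensation, hydroxide may add to C2 of ring C of unit 1 and open or cleave the chromone, and the poorly soluble aldehyde may react incompletely. The fallback sets out from phenol 5, returns at benzyl ether 10 and replaces steps 4 to 6. Paeonol 8 and 4-fluorobenzaldehyde 6 would be condensed first (KOH, EtOH, rt) to the E fluorochalcone F8, which I2 in DMSO should cyclise to 4'-fluoro-7-methoxyflavone F9. The C8 phenoxide of 5 would then displace the fluoride of F9, which is activated through the conjugated path from ring B over C2=C3 to the C4 carbonyl, in an SNAr (Cs2CO3, DMSO, 130 °C). This gives 10 directly, and unit 1 never meets hydroxide.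

Step 3. Site selectivity may be lost, with benzylation at O8 or at both oxygens and isomers that are hard to separate. The fallback sets out from 1 and returns at 5. The oxygens would be told apart on the acetophenone, where the C4 hydroxyl (para to the acetyl group) is the most acidic and the C2 hydroxyl is held in a hydrogen bond. BnBr/NaHCO3 in DMF should give 1-(4-benzyloxy-2,3-dihydroxyphenyl)ethanone F10. LiN(SiMe3)2 (4.2 equiv) and acid chloride 2 would then give the benzyloxy diketone F11. TsOH·H2O in toluene at 80 °C, mild enough for the benzyl ether, should cyclodehydrate F11 to 5.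

**Further compounds**

F1 | step 9 | 2,6-dihydroxy-4-methoxyacetophenone | CC(=O)c1c(O)cc(OC)cc1O
F2 | step 9 | (E)-3-(4-{[7-benzyloxy-2-(4-methoxyphenyl)-4-oxo-4H-chromen-8-yl]oxy}phenyl)-1-(2,6-dihydroxy-4-methoxyphenyl)prop-2-en-1-one | COc1ccc(-c2cc(=O)c3ccc(OCc4ccccc4)c(Oc4ccc(/C=C/C(=O)c5c(O)cc(OC)cc5O)cc4)c3o2)cc1
F3 | step 9 | 7-benzyloxy-8-[4-(5-hydroxy-7-methoxy-4-oxo-4H-chromen-2-yl)phenoxy]-2-(4-methoxyphenyl)-4H-chromen-4-one | COc1ccc(-c2cc(=O)c3ccc(OCc4ccccc4)c(Oc4ccc(-c5cc(=O)c6c(O)cc(OC)cc6o5)cc4)c3o2)cc1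
F4 | step 9 | 7-hydroxy-8-[4-(5-hydroxy-7-methoxy-4-oxo-4H-chromen-2-yl)phenoxy]-2-(4-methoxyphenyl)-4H-chromen-4-one | COc1ccc(-c2cc(=O)c3ccc(O)c(Oc4ccc(-c5cc(=O)c6c(O)cc(OC)cc6o5)cc4)c3o2)cc1
F5 | step 9 | 7-acetoxy-8-[4-(5-acetoxy-7-methoxy-4-oxo-4H-chromen-2-yl)phenoxy]-2-(4-methoxyphenyl)-4H-chromen-4-one | COc1ccc(-c2cc(=O)c3ccc(OC(C)=O)c(Oc4ccc(-c5cc(=O)c6c(OC(C)=O)cc(OC)cc6o5)cc4)c3o2)cc1
F6 | step 9 | 7-acetoxy-8-[4-(5-acetoxy-7-methoxy-4-oxo-4H-chromen-2-yl)phenoxy]-2-(4-methoxyphenyl)-5-(trifluoroacetoxy)-4H-chromen-4-one | COc1ccc(-c2cc(=O)c3c(OC(=O)C(F)(F)F)cc(OC(C)=O)c(Oc4ccc(-c5cc(=O)c6c(OC(C)=O)cc(OC)cc6o5)cc4)c3o2)cc1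
F7 | step 9 | 7-acetoxy-8-[4-(5-acetoxy-7-methoxy-4-oxo-4H-chromen-2-yl)phenoxy]-5-hydroxy-2-(4-methoxyphenyl)-4H-chromen-4-one | COc1ccc(-c2cc(=O)c3c(O)cc(OC(C)=O)c(Oc4ccc(-c5cc(=O)c6c(OC(C)=O)cc(OC)cc6o5)cc4)c3o2)cc1
F8 | step 5 | (E)-3-(4-fluorophenyl)-1-(2-hydroxy-4-methoxyphenyl)prop-2-en-1-one | COc1ccc(C(=O)/C=C/c2ccc(F)cc2)c(O)c1
F9 | step 5 | 4'-fluoro-7-methoxyflavone | COc1ccc2c(=O)cc(-c3ccc(F)cc3)oc2c1
F10 | step 3 | 1-(4-benzyloxy-2,3-dihydroxyphenyl)ethanone | CC(=O)c1ccc(OCc2ccccc2)c(O)c1O
F11 | step 3 | 1-(4-benzyloxy-2,3-dihydroxyphenyl)-3-(4-methoxyphenyl)propane-1,3-dione | COc1ccc(C(=O)CC(=O)c2ccc(OCc3ccccc3)c(O)c2O)cc1
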